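The target is a 2-hydroxybenzophenone: on the benzo ring of the chromene, the C7 hydroxyl sits ortho to C6, which carries the ketone. The route rests on disconnecting the ketone carbon–C6 bond as an anionic Fries shift. Both halves are first united through O7 as the aryl ester of 6-bromo-2,2-dimethyl-2H-chromen-7-ol with MOM-protected 3-hydroxy-2-prenylbenzoic acid, a skeleton that is trivial to assemble. Bromine–lithium exchange at C6 then moves the aroyl group from O7 to C6: one operation forges the diaryl ketone bond regiospecifically and releases the C7 phenol without any protecting group on the chromene. Mild acidic removal of the MOM group completes the synthesis.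

Key step: step 7

Remark on the chemistry: the target has no stereocentre and no stereogenic double bond. The stereocentres that appear in 3, 4, 5 and 11 are racemic and are erased within the step that creates them.

**Step 1**
Reactants: 1 3-hydroxybenzaldehyde
Product: 2 3-(methoxymethoxy)benzaldehyde
Conditions: MOMCl (1.3 equiv), K2CO3 (2 equiv), DMF, 0 °C → rt
Reagents that add atoms: chloromethyl methyl ether, COCCl
Why: Williamson-type O-alkylation of the phenoxide installs the MOM acetal, which later serves as an ortho-directing group and survives organolithium reagents.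

**Step 2**
Reactants: 2 3-(methoxymethoxy)benzaldehyde
Product: 6 3-(methoxymethoxy)-2-(3-methylbut-2-en-1-yl)benzaldehyde, via lithium α-amino alkoxide 3 (not isolated), via C2-lithiated amino alkoxide 4 (not isolated), via C2-prenylated amino alkoxide 5 (not isolated)
Conditions: Me2NCH2CH2N(Me)Li (1.1 equiv, from the amine and n-BuLi), THF, −20 °C; n-BuLi (3 equiv), −20 °C; prenyl bromide (5 equiv), −78 °C → rt; H2O
Reagents that add atoms: 1-bromo-3-methylbut-2-ene (prenyl bromide), CC(C)=CCBr
Why: In situ α-amino alkoxide protection of the aldehyde followed by directed ortho-metalation should place lithium at C2, the position shared by the amino alkoxide and the OMOM director, and SN2 alkylation of aryllithium 4 with prenyl bromide followed by hydrolysis returns the aldehyde (the hemiaminal centre is racemic and is lost on work-up).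

**Step 3**
Reactants: 6 3-(methoxymethoxy)-2-(3-methylbut-2-en-1-yl)benzaldehyde
Product: 7 3-(methoxymethoxy)-2-(3-methylbut-2-en-1-yl)benzoic acid
Conditions: NaClO2, NaH2PO4, 2-methyl-2-butene (excess), t-BuOH/H2O, rt
Reagents that add atoms: sodium chlorite, [Na+].[O-]Cl=O
Why: Pinnick oxidation converts the aldehyde to the acid at buffered pH, and the large excess of 2-methyl-2-butene scavenges HOCl so that the prenyl alkene and the MOM acetal should be untouched.

**Step 4**
Reactants: 8 4-bromobenzene-1,3-diol (4-bromoresorcinol); 9 3-methylbut-2-enoic acid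
Product: 10 6-bromo-7-hydroxy-2,2-dimethylchroman-4-one
Conditions: P2O5/MeSO3H (1:10 w/w), 70 °C
Reagents that add atoms: none
Why: Friedel–Crafts acylation at C6 of the resorcinol (ortho to one OH, para to the other, with C4 blocked by bromine) followed by oxa-Michael closure of the neighbouring OH onto the enone should give the 2,2-dimethylchromanone with bromine at C6 and the free phenol at C7.

**Step 5**
Reactants: 10 6-bromo-7-hydroxy-2,2-dimethylchroman-4-one
Product: 12 6-bromo-2,2-dimethyl-2H-chromen-7-ol, via chromane-4,7-diol 11 (not isolated)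
Conditions: NaBH4 (excess), THF/MeOH, 0 °C → rt; then 2 M aq. HCl to pH 1, rt
Reagents that add atoms: none
Why: Borohydride reduction gives the racemic benzylic alcohol 11, whose C4 cation is stabilised by the para C7 oxygen and the ortho ring oxygen, so acidification should trigger E1 dehydration to the C3=C4 chromene and erase the C4 stereocentre.

**Step 6**
Reactants: 7 3-(methoxymethoxy)-2-(3-methylbut-2-en-1-yl)benzoic acid; 12 6-bromo-2,2-dimethyl-2H-chromen-7-ol
Product: 13 6-bromo-2,2-dimethyl-2H-chromen-7-yl 3-(methoxymethoxy)-2-(3-methylbut-2-en-1-yl)benzoate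
Conditions: DCC, DMAP (cat.), CH2Cl2, 0 °C → rt
Reagents that add atoms: none
Why: Steglich esterification via the acylpyridinium species should acylate the hindered bromophenol under neutral conditions that leave the MOM acetal and both alkenes intact.

**Step 7**
Reactants: 13 6-bromo-2,2-dimethyl-2H-chromen-7-yl 3-(methoxymethoxy)-2-(3-methylbut-2-en-1-yl)benzoate
Product: 16 [7-hydroxy-2,2-dimethyl-2H-chromen-6-yl][3-(methoxymethoxy)-2-(3-methylbut-2-en-1-yl)phenyl]methanone, via aryllithium 14 (not isolated), via lithium phenoxide 15 (not isolated)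
Conditions: t-BuLi (2.1 equiv), THF, −95 °C → −20 °C; then H2O
Reagents that add atoms: none
Why: Bromine–lithium exchange at C6 (irreversible with two equivalents of t-BuLi and far faster at −95 °C than carbonyl addition) gives aryllithium 14, whose C6 carbanion adds to the ester carbonyl held on the neighbouring O7; cleavage of the acyl–O7 bond then gives lithium phenoxide 15, protonated on quench. The closest known reaction type is the anionic Fries rearrangement of ortho-haloaryl benzoates to 2-hydroxybenzophenones started by halogen–metal exchange. No ring of the product is closed; the only cyclic arrangement is the four-centre addition–elimination transition structure (4-exo-trig attack on the carbonyl), which opens to the ketone. No stereocentre is formed. The step needs exchange to win over attack of t-BuLi on the ester and over deprotonation of the benzylic–allylic CH2, which the very fast exchange of an oxygen-flanked aryl bromide at low temperature should secure; the site of acylation is fixed by the bromine at C6, and the 1,3-relationship of C6 to the ester carbonyl makes the transfer intramolecular. The phenoxide formed shields the new ketone from further organolithium addition.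

**Step 8**
Reactants: 16 [7-hydroxy-2,2-dimethyl-2H-chromen-6-yl][3-(methoxymethoxy)-2-(3-methylbut-2-en-1-yl)phenyl]methanone
Product: 17 cudraphenone A
Conditions: 3 M aq. HCl, MeOH, rt
Reagents that add atoms: none
Why: Acid-catalysed acetal cleavage (transfer of the methoxymethyl group to methanol) frees the ring-A phenol, and room temperature with dilute acid should avoid cyclisation of that phenol onto the prenyl group and hydration of the chromene.

**Compound list**
1 | 3-hydroxybenzaldehyde | O=Cc1cccc(O)c1 | starting material
2 | 3-(methoxymethoxy)benzaldehyde | COCOc1cccc(C=O)c1 | intermediate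
3 | lithium {[2-(dimethylamino)ethyl](methyl)amino}[3-(methoxymethoxy)phenyl]methanolate (racemic, not isolated) | [Li+].[O-]C(N(C)CCN(C)C)c1cccc(OCOC)c1 | intermediate
4 | C2-lithio derivative of 3 (racemic, not isolated) | [Li+].[O-]C(N(C)CCN(C)C)c1cccc(OCOC)c1[Li] | intermediate
5 | lithium {[2-(dimethylamino)ethyl](methyl)amino}[3-(methoxymethoxy)-2-(3-methylbut-2-en-1-yl)phenyl]methanolate (racemic, not isolated) | [Li+].[O-]C(N(C)CCN(C)C)c1cccc(OCOC)c1CC=C(C)C | intermediate
6 | 3-(methoxymethoxy)-2-(3-methylbut-2-en-1-yl)benzaldehyde | COCOc1cccc(C=O)c1CC=C(C)C | intermediate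
7 | 3-(methoxymethoxy)-2-(3-methylbut-2-en-1-yl)benzoic acid | COCOc1cccc(C(=O)O)c1CC=C(C)C | intermediate
8 | 4-bromobenzene-1,3-diol (4-bromoresorcinol) | Oc1ccc(Br)c(O)c1 | starting material
9 | 3-methylbut-2-enoic acid | CC(C)=CC(=O)O | starting material
10 | 6-bromo-7-hydroxy-2,2-dimethylchroman-4-one | CC1(C)CC(=O)c2cc(Br)c(O)cc2O1 | intermediate
11 | 6-bromo-2,2-dimethylchromane-4,7-diol (racemic, not isolated) | CC1(C)CC(O)c2cc(Br)c(O)cc2O1 | intermediate
12 | 6-bromo-2,2-dimethyl-2H-chromen-7-ol | CC1(C)C=Cc2cc(Br)c(O)cc2O1 | intermediate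
13 | 6-bromo-2,2-dimethyl-2H-chromen-7-yl 3-(methoxymethoxy)-2-(3-methylbut-2-en-1-yl)benzoate | COCOc1cccc(C(=O)Oc2cc3OC(C)(C)C=Cc3cc2Br)c1CC=C(C)C | intermediate
14 | 6-lithio-2,2-dimethyl-2H-chromen-7-yl 3-(methoxymethoxy)-2-(3-methylbut-2-en-1-yl)benzoate (not isolated) | COCOc1cccc(C(=O)Oc2cc3OC(C)(C)C=Cc3cc2[Li])c1CC=C(C)C | intermediate
15 | lithium 6-[3-(methoxymethoxy)-2-(3-methylbut-2-en-1-yl)benzoyl]-2,2-dimethyl-2H-chromen-7-olate (not isolated) | COCOc1cccc(C(=O)c2cc3C=CC(C)(C)Oc3cc2[O-])c1CC=C(C)C.[Li+] | intermediate
16 | [7-hydroxy-2,2-dimethyl-2H-chromen-6-yl][3-(methoxymethoxy)-2-(3-methylbut-2-en-1-yl)phenyl]methanone | COCOc1cccc(C(=O)c2cc3C=CC(C)(C)Oc3cc2O)c1CC=C(C)C | intermediate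
17 | cudraphenone A, [3-hydroxy-2-(3-methylbut-2-en-1-yl)phenyl](7-hydroxy-2,2-dimethyl-2H-chromen-6-yl)methanone | CC(C)=CCc1c(O)cccc1C(=O)c1cc2c(cc1O)OC(C)(C)C=C2 | target

**Step count**
Total steps: 8. Longest linear sequence: 6 steps (1, 2, 3, 6, 7, 8); steps 4 and 5 form the second branch.

**Steps most likely to fail**

Step 7 (key step). Addition of the alkyllithium to the ester carbonyl, deprotonation at the benzylic–allylic CH2, or intermolecular acyl transfer may compete with the exchange and rearrangement. The fallback sets out from 12 (together with aldehyde 6) and comes back at 16, replacing steps 3, 6 and 7. Bromophenol 12 is treated with t-BuLi (3 equiv) in THF at −78 °C, so that deprotonation and bromine–lithium exchange give lithium 6-lithio-2,2-dimethyl-2H-chromen-7-olate F1. Addition of F1 to aldehyde 6 should give the racemic carbinol (7-hydroxy-2,2-dimethyl-2H-chromen-6-yl)[3-(methoxymethoxy)-2-(3-methylbut-2-en-1-yl)phenyl]methanol F2. Oxidation of this benzylic alcohol with activated MnO2 in CH2Cl2 should then give ketone 16.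

Step 2. Lithiation may be incomplete or misdirected, the excess butyllithium may consume the prenyl bromide, and allylic transposition during alkylation may give the reverse-prenyl pattern. The fallback sets out from 1 and comes back at 6. O-Allylation of 1 (allyl bromide, K2CO3, acetone) gives 3-(allyloxy)benzaldehyde F3. Aromatic Claisen rearrangement (N,N-diethylaniline, 190 °C) should favour migration to the carbon between the oxygen and the formyl group, giving 2-allyl-3-hydroxybenzaldehyde F4 after chromatography. MOM protection (MOMCl, K2CO3, DMF) gives 2-allyl-3-(methoxymethoxy)benzaldehyde F5. Cross-metathesis with excess 2-methyl-2-butene (Grubbs II catalyst, CH2Cl2, 40 °C) should convert the allyl into the prenyl group and return aldehyde 6.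

Step 5. Hydride reduction may be sluggish once the para phenol is deprotonated, and the electron-rich chromene may dimerise or rehydrate during the one-pot aqueous acid dehydration. The fallback sets out from 10 and comes back at 12. Silylation (TBSCl, imidazole, DMF) gives 6-bromo-7-[(tert-butyldimethylsilyl)oxy]-2,2-dimethylchroman-4-one F6. Reduction with NaBH4 in MeOH gives racemic 6-bromo-7-[(tert-butyldimethylsilyl)oxy]-2,2-dimethylchroman-4-ol F7. Separate anhydrous dehydration (cat. p-TsOH, toluene, 80 °C) gives [(6-bromo-2,2-dimethyl-2H-chromen-7-yl)oxy](tert-butyl)dimethylsilane F8. Desilylation with TBAF in THF at 0 °C should then return 12.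

**Further compounds**
F1 | step 7 | lithium 6-lithio-2,2-dimethyl-2H-chromen-7-olate | [Li]c1cc2C=CC(C)(C)Oc2cc1[O-].[Li+]
F2 | step 7 | (7-hydroxy-2,2-dimethyl-2H-chromen-6-yl)[3-(methoxymethoxy)-2-(3-methylbut-2-en-1-yl)phenyl]methanol (racemic) | COCOc1cccc(C(O)c2cc3C=CC(C)(C)Oc3cc2O)c1CC=C(C)C
F3 | step 2 | 3-(allyloxy)benzaldehyde | C=CCOc1cccc(C=O)c1
F4 | step 2 | 2-allyl-3-hydroxybenzaldehyde | C=CCc1c(O)cccc1C=O
F5 | step 2 | 2-allyl-3-(methoxymethoxy)benzaldehyde | COCOc1cccc(C=O)c1CC=C
F6 | step 5 | 6-bromo-7-[(tert-butyldimethylsilyl)oxy]-2,2-dimethylchroman-4-one | CC1(C)CC(=O)c2cc(Br)c(O[Si](C)(C)C(C)(C)C)cc2O1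
F7 | step 5 | 6-bromo-7-[(tert-butyldimethylsilyl)oxy]-2,2-dimethylchroman-4-ol (racemic) | CC1(C)CC(O)c2cc(Br)c(O[Si](C)(C)C(C)(C)C)cc2O1
F8 | step 5 | [(6-bromo-2,2-dimethyl-2H-chromen-7-yl)oxy](tert-butyl)dimethylsilane | CC1(C)C=Cc2cc(Br)c(O[Si](C)(C)C(C)(C)C)cc2O1
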